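At late times the flask has one end to go to. In the runs so far J and G sum to about the J charged, as in the west run at 40.0 min with 65.2% and 35.3%, so J ends as G and what stays open is the pace.

| setting | north-east | west | south-west | flask |
|---|---|---|---|---|
| J | 0.050 M | 0.050 M | 0.10 M | 0.050 M |
| D | 1.3 equiv | 3 equiv | 2 equiv | 2.00 equiv |
| L | 0.031 mol% | 0.031 mol% | 0.031 mol% | 0.031 mol% |
| remark | run made earlier | run made earlier | run made earlier |  |

- north-east (time / min: G / %, J / %): 3.00: 2.0, 98.1; 6.00: 4.7, 95.2; 15.0: 11.2, 88.8; 40.0: 27.6, 70.9
- west (time / min: G / %, J / %): 5.00: 4.0, 95.1; 12.0: 10.7, 89.2; 25.0: 21.8, 77.6; 40.0: 35.3, 65.2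
- south-west (time / min: G / %, J / %): 5.00: 4.5, 94.1; 12.0: 13.7, 87.7; 25.0: 26.7, 72.9; 40.0: 42.6, 58.8

(standard deviation of a reading: 0.5 percentage points)

- factor on the rate of making G when 5.0% of the J are converted if D is charged twice over
- factor on the rate when 5.0% of the J are converted if L is charged at 0.3 mol% instead

Two chemists dispute that pace. Anna holds that each L turns over on its own, so she divides by it. For the west run she gets 28.5 min⁻¹: this is T, the G made per L charged per minute from the start to a reading, the turnover frequency. The north-east run gives 22.3 min⁻¹ and the south-west run 34.4 min⁻¹.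

The flask has the J and L of the north-east and west runs, with D between theirs, so she takes their mean, 25.4 min⁻¹. A new loading at unchanged J and D leaves T alone, she says, so the rate follows the charge, a factor of 9.68. From the north-east and west runs she puts doubled D at 1.23.

Ben sees the molar rate of the south-west run, averaged up to 40.0 min, at 2.41 times that of the west run, with the molarity of L doubled. He holds J near zero order and lays that factor mainly on L. Anna answers that T is higher in the south-west run, where the molarities of J and D also stand higher. She grants him the inside of one run: the west run gives T of 28.1 min⁻¹ at 25.0 min and 28.5 min⁻¹ at 40.0 min, though J falls.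

Ben's side is the forecast, 1.1 for doubled D and 13 for the new loading, lower than Anna on D and higher on L, on the ground “With J near zero order, this is mostly L, order about 1.0–1.25”.

The flask gives 1.14 and 9.68.

    J + L ⇌ Q (K = 26.0 M⁻¹, k = 6900 M⁻¹ min⁻¹)
    Q → X + Z (k = 160 min⁻¹)
    D + X ⇌ E (K = 23.0 M⁻¹, k = 3600 M⁻¹ min⁻¹)
    E → L + G (k = 73.0 min⁻¹)

The apparent order in L at 5.0% conversion is 1.0, and the flask's G of 46.2% at 1.00 h makes its T 24.9 min⁻¹. At 0.472 h in the flask, E falls back to D and X at 2.1 times the rate at which it goes on to L and G, while its net making and using stand at a ratio of 1.00.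

The runs were computed from invented constants; the scatter is artificial.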